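**Plan**

1. Retrosynthesis: the diene is cut at C3–C4 (Suzuki coupling) and the amide at N–C1, which separates an alkenylboronate C4–C17 from a 2-aminonaphthoquinone. The quinone ring is then cut at C4–C4a and C1–C8a into an aryl Grignard reagent and a semisquaric ester. The chain is cut at the ketal C–O bonds, C13–C14, C11–C12, C9–C10 and C6–C7.
2. Enabling feature: the quinone ring carbons C1–C2–C3–C4 form a four-carbon unit with oxygen on C1 and C4, a heteroatom on C2 and hydrogen on C3, which is the pattern of a squaric acid derivative. This unit is fused to a benzoate ring (C4a–C8a) in which C4a is the only unsubstituted carbon ortho to C8a.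
3. Forward, chain: double crotylation of 2-methylpropane-1,3-diol with two molecules of the crotyl donor gives C4–C11 plus one carbon that is later removed by ozonolysis. A temporary iodo-tetrahydropyran masks O9 and the C4=C5 alkene. A third crotylation, a Stetter reaction and a directed reduction/ketalisation then close the dioxabicyclo[3.2.1]octane, after which the temporary ring is opened and the alkene is borylated by cross-metathesis.
4. Forward, arene: the Grignard reagent of a protected iodoresorcylate adds to isopropyl semisquarate, and the 4-aryl-4-hydroxycyclobutenone ring-expands thermally to the naphthoquinone, the last ring of the skeleton. Ammonia replaces the alkoxy group, the amine is acylated with (Z)-3-iodo-2-methylacryloyl chloride, the halves are joined by Suzuki coupling and the 4-methoxybenzyl groups are removed.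
5. Stereochemistry: C6, C7, C9, C10, C11 and C12 come from one iridium–SEGPHOS crotylation catalyst system (S-ligand, then R-ligand), C8 from the arm-selective iodoetherification, C13 from a hydroxyl-directed 1,3-anti reduction, and C16 from the geometry of the bicyclic ketal. The 4E alkene comes from cross-metathesis and the 2Z alkene from chelation-controlled carbomagnesiation of propargyl alcohol; both are retained in the coupling.

Key step: step 14

Remark: locants C1–C17 are those of the target side chain (C1 amide carbon, C16 ketal carbon) and C1–C8a those of the naphthoquinone. The SEGPHOS enantiomers in steps 1 and 4 are assigned on the assumption that the (S)-ligand gives the (S)-carbinol in this series; the SMILES define the configuration required.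

**Route**

Step 1
Reactants: 1 2-methylpropane-1,3-diol; 2 but-3-en-2-yl acetate (racemic; two molecules are taken up, one at each hydroxymethyl group)
Product: 4 (3S,4S,6S,7S)-3,5,7-trimethylnona-1,8-diene-4,6-diol, via mono-crotylated diol 3 (not isolated)
Conditions: 2 (4 equiv), [Ir(cod)Cl]2 (5 mol %), (S)-SEGPHOS (10 mol %), 4-cyano-3-nitrobenzoic acid (20 mol %), K3PO4 (20 mol %), THF/H2O, 70 °C
Reagents that add atoms: but-3-en-2-yl acetate (second molecule of 2), CC(OC(C)=O)C=C
Why: Iridium-catalysed transfer-hydrogenative double crotylation (Krische crotylation), in which each primary alcohol is dehydrogenated in turn and each aldehyde takes up one crotyl unit from one molecule of 2 in an anti sense through a closed chair transition state under catalyst control, so that both carbinols (C7, C9) should form S with anti methyl groups (C6, C10), while C8 is not a stereocentre in 4 and either hydroxymethyl group may react first.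

Step 2
Reactants: 4 (3S,4S,6S,7S)-3,5,7-trimethylnona-1,8-diene-4,6-diol
Product: 5 (2S,3R,4R,5R,6S)-6-[(2S)-but-3-en-2-yl]-2-(iodomethyl)-3,5-dimethyloxan-4-ol
Conditions: I2, NaHCO3, MeCN, 0 °C
Reagents that add atoms: iodine, II
Why: Iodoetherification (6-exo) through a chair transition state, in which only O9 can close a tetrahydropyran that keeps three of the four existing ring substituents equatorial with the iodomethyl group equatorial at the temporary centre C5, whereas the ring from O7 would be all-cis, so that O9 and the C4=C5 alkene should be masked together and the choice between the two diastereotopic arms makes C8 a stereocentre of the required configuration.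

Step 3
Reactants: 5 (2S,3R,4R,5R,6S)-6-[(2S)-but-3-en-2-yl]-2-(iodomethyl)-3,5-dimethyloxan-4-ol
Product: 7 2-[4-hydroxy-6-(iodomethyl)-3,5-dimethyloxan-2-yl]propan-1-ol (stereocentres as in 5), via C11 aldehyde 6 (not isolated)
Conditions: O3, CH2Cl2/MeOH, −78 °C; then NaBH4, −78 °C to rt
Reagents that add atoms: ozone, [O-][O+]=O
Why: Ozonolysis of the one remaining alkene followed by borohydride reduction in the same flask touches no stereocentre and avoids handling the epimerisable aldehyde 6.

Step 4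
Reactants: 7 2-[4-hydroxy-6-(iodomethyl)-3,5-dimethyloxan-2-yl]propan-1-ol; 2 but-3-en-2-yl acetate
Product: 8 2-[4-hydroxy-6-(iodomethyl)-3,5-dimethyloxan-2-yl]-4-methylhex-5-en-3-ol (C11 R, C12 R; C10/C11 syn, C11/C12 anti)
Conditions: [Ir(cod)Cl]2 (5 mol %), (R)-SEGPHOS (10 mol %), 4-cyano-3-nitrobenzoic acid (20 mol %), K3PO4 (20 mol %), THF/H2O, 70 °C
Reagents that add atoms: none
Why: Krische crotylation from the alcohol oxidation level with the enantiomeric ligand, in which the aldehyde exists only transiently (guarding C10) and catalyst-controlled anti crotylation should set C11 and C12 in the sense that Felkin–Anh addition also favours, the secondary ring hydroxyl being left alone.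

Step 5
Reactants: 8 2-[4-hydroxy-6-(iodomethyl)-3,5-dimethyloxan-2-yl]-4-methylhex-5-en-3-ol
Product: 9 3-hydroxy-4-[4-hydroxy-6-(iodomethyl)-3,5-dimethyloxan-2-yl]-2-methylpentanal
Conditions: O3, CH2Cl2, −78 °C; then PPh3
Reagents that add atoms: ozone, [O-][O+]=O
Why: Ozonolysis with phosphine work-up should give the β-hydroxy aldehyde, which is used crude to avoid epimerisation at C12.

Step 6
Reactants: 9 3-hydroxy-4-[4-hydroxy-6-(iodomethyl)-3,5-dimethyloxan-2-yl]-2-methylpentanal; 10 but-3-en-2-one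
Product: 11 7-hydroxy-8-[4-hydroxy-6-(iodomethyl)-3,5-dimethyloxan-2-yl]-6-methylnonane-2,5-dione
Conditions: 3-benzyl-5-(2-hydroxyethyl)-4-methylthiazolium chloride (20 mol %), Et3N, dioxane, 60 °C
Reagents that add atoms: none
Why: Stetter reaction, in which the carbene from the thiazolium salt turns the aldehyde into an acyl anion equivalent (Breslow intermediate) that adds 1,4 to methyl vinyl ketone and so installs C14–C17 as a 1,4-diketone in one step.

Step 7
Reactants: 11 7-hydroxy-8-[4-hydroxy-6-(iodomethyl)-3,5-dimethyloxan-2-yl]-6-methylnonane-2,5-dione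
Product: 13 2-(iodomethyl)-3,5-dimethyl-6-{1-[(1S,3R,4R,5S)-1,4-dimethyl-2,8-dioxabicyclo[3.2.1]octan-3-yl]ethyl}oxan-4-ol, via anti-diol ketone 12 (not isolated)
Conditions: Me4NBH(OAc)3, MeCN/AcOH (1:1), −30 °C; then CSA (cat.), CH2Cl2, rt
Reagents that add atoms: none
Why: Evans–Saksena reduction, in which the C11 hydroxyl exchanges onto boron and delivers hydride intramolecularly to C13 through a chair transition state, should give the 1,3-anti diol and leave the undirected C16 ketone alone, and acid then closes the thermodynamically favoured 2,8-dioxabicyclo[3.2.1]octane from O11, O13 and C16, whose configuration at C16 is dictated by the bicycle.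

Step 8
Reactants: 13 2-(iodomethyl)-3,5-dimethyl-6-{1-[(1S,3R,4R,5S)-1,4-dimethyl-2,8-dioxabicyclo[3.2.1]octan-3-yl]ethyl}oxan-4-ol
Product: 14 (3S,4S,5R,6R,7R)-7-[(1S,3S,4R,5S)-1,4-dimethyl-2,8-dioxabicyclo[3.2.1]octan-3-yl]-3,5-dimethyloct-1-ene-4,6-diol
Conditions: Zn dust, AcOH, EtOH, 50 °C
Reagents that add atoms: none
Why: Zinc insertion into the C–I bond and β-elimination of the ring alkoxide (Boord-type reductive fragmentation) should open the temporary tetrahydropyran and return the C4=C5 alkene and O9–H.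

Step 9
Reactants: 14 (3S,4S,5R,6R,7R)-7-[(1S,3S,4R,5S)-1,4-dimethyl-2,8-dioxabicyclo[3.2.1]octan-3-yl]-3,5-dimethyloct-1-ene-4,6-diol; 15 4,4,5,5-tetramethyl-2-vinyl-1,3,2-dioxaborolane
Product: 16 (E)-alkenylboronate of the C4–C17 chain (pinacol ester on C4; 7,9-diol and ketal as in 14)
Conditions: second-generation Hoveyda–Grubbs catalyst (10 mol %), CH2Cl2, 40 °C
Reagents that add atoms: none
Why: Olefin cross-metathesis with the vinylboronic ester should give the (E)-alkenylboronate for steric reasons, with hydroxyls and ketal tolerated and no stereocentre involved.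

Step 10
Reactants: 17 2,4-dihydroxy-3-methylbenzoic acid
Product: 18 2,4-dihydroxy-5-iodo-3-methylbenzoic acid
Conditions: N-iodosuccinimide, MeCN, 0 °C to rt
Reagents that add atoms: N-iodosuccinimide, O=C1CCC(=O)N1I
Why: Electrophilic aromatic iodination goes to C5, which is ortho to one hydroxyl and para to the other and is the only free activated position.

Step 11
Reactants: 18 2,4-dihydroxy-5-iodo-3-methylbenzoic acid
Product: 19 4-methoxybenzyl 5-iodo-2,4-bis[(4-methoxybenzyl)oxy]-3-methylbenzoate
Conditions: 4-methoxybenzyl chloride (3.5 equiv), K2CO3, Bu4NI (cat.), DMF, 50 °C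
Reagents that add atoms: 4-methoxybenzyl chloride, COc1ccc(CCl)cc1
Why: Threefold O-alkylation (Williamson ether synthesis and carboxylate alkylation) puts one acid-labile group on the acid and on both phenols.

Step 12
Reactants: 20 3,4-diisopropoxycyclobut-3-ene-1,2-dione (diisopropyl squarate)
Product: 22 3-isopropoxycyclobut-3-ene-1,2-dione, via hydroxycyclobutenone 21 (not isolated)
Conditions: LiAlH(OtBu)3, THF, −78 °C; then 6 M HCl, rt
Reagents that add atoms: none
Why: Hindered-hydride 1,2-reduction of one squarate carbonyl followed by acid-promoted allylic transposition of 21 with loss of propan-2-ol is the established route to the semisquaric ester.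

Step 13
Reactants: 19 4-methoxybenzyl 5-iodo-2,4-bis[(4-methoxybenzyl)oxy]-3-methylbenzoate; 22 3-isopropoxycyclobut-3-ene-1,2-dione
Product: 24 4-methoxybenzyl 5-(1-hydroxy-2-isopropoxy-4-oxocyclobut-2-en-1-yl)-2,4-bis[(4-methoxybenzyl)oxy]-3-methylbenzoate (racemic), via arylmagnesium chloride 23 (not isolated)
Conditions: iPrMgCl·LiCl, THF, −40 °C; then 22, −78 °C
Reagents that add atoms: none
Why: Iodine–magnesium exchange with the turbo-Grignard reagent tolerates the ester at low temperature, and the aryl Grignard should add 1,2 to the ketone-like carbonyl next to C–OiPr and not to the vinylogous ester carbonyl, as is general for alkoxycyclobutenediones.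

Step 14
Reactants: 24 4-methoxybenzyl 5-(1-hydroxy-2-isopropoxy-4-oxocyclobut-2-en-1-yl)-2,4-bis[(4-methoxybenzyl)oxy]-3-methylbenzoate
Product: 27 4-methoxybenzyl 6-isopropoxy-2,4-bis[(4-methoxybenzyl)oxy]-3-methyl-5,8-dioxo-5,8-dihydronaphthalene-1-carboxylate, via aryl vinylketene 25 (not isolated), via hydroquinone 26 (not isolated)
Conditions: p-xylene, 138 °C, under air
Reagents that add atoms: none
Why: Heating opens the cyclobutenone by a conrotatory four-electron electrocyclic reaction in which the hydroxyl rotates outward and the aryl group inward, giving aryl vinylketene 25; its ketene carbon then closes onto the ortho carbon C4a in a six-electron electrocyclisation (bond C4–C4a, six-membered carbocycle), and tautomerisation gives hydroquinone 26, which air oxidises to quinone 27. The closest known reaction type is the Moore–Liebeskind ring expansion of 4-aryl-4-hydroxycyclobutenones to 1,4-naphthoquinones. No stereocentre is formed, and the racemic carbinol centre of 24 is destroyed. Two kinds of regiocontrol are needed: closure can only go to C4a because the other ortho carbon (C8) carries an ether group, and the isopropoxy group must end on C2 next to C1/C8a, which is fixed because step 13 joined the aryl carbon C8a to the carbonyl carbon adjacent to C–OiPr. Running the thermolysis under air should oxidise 26 as it forms, before its C4 hydroxyl can lactonise onto the peri ester.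

Step 15
Reactants: 27 4-methoxybenzyl 6-isopropoxy-2,4-bis[(4-methoxybenzyl)oxy]-3-methyl-5,8-dioxo-5,8-dihydronaphthalene-1-carboxylate
Product: 28 4-methoxybenzyl 6-amino-2,4-bis[(4-methoxybenzyl)oxy]-3-methyl-5,8-dioxo-5,8-dihydronaphthalene-1-carboxylate
Conditions: NH3 (7 M in MeOH), THF, 0 °C
Reagents that add atoms: ammonia, N
Why: Addition–elimination of ammonia at C2 of the 2-alkoxyquinone (a vinylogous ester) should give the aminoquinone without change of the substitution pattern.

Step 16
Reactants: 29 prop-2-yn-1-ol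
Product: 31 (Z)-3-iodo-2-methylprop-2-en-1-ol, via alkenylmagnesium alkoxide 30 (not isolated)
Conditions: MeMgBr (2.5 equiv), CuI (10 mol %), THF, −10 °C to rt; then I2, −10 °C
Reagents that add atoms: methylmagnesium bromide, C[Mg]Br; iodine, II
Why: Copper-catalysed carbomagnesiation of propargyl alcohol, in which the magnesium alkoxide directs anti addition so that magnesium ends on C3 cis to the oxygen-bearing carbon, followed by iodinolysis with retention, should give the Z iodide.

Step 17
Reactants: 31 (Z)-3-iodo-2-methylprop-2-en-1-ol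
Product: 32 (Z)-3-iodo-2-methylprop-2-enoic acid
Conditions: TEMPO (20 mol %), PhI(OAc)2, MeCN/H2O, rt
Reagents that add atoms: water, O
Why: TEMPO-catalysed oxidation with PhI(OAc)2 in the presence of water takes the alcohol through the aldehyde hydrate to the acid under nearly neutral conditions that should keep the Z geometry.

Step 18
Reactants: 28 4-methoxybenzyl 6-amino-2,4-bis[(4-methoxybenzyl)oxy]-3-methyl-5,8-dioxo-5,8-dihydronaphthalene-1-carboxylate; 32 (Z)-3-iodo-2-methylprop-2-enoic acid
Product: 34 4-methoxybenzyl 6-[(Z)-3-iodo-2-methylprop-2-enamido]-2,4-bis[(4-methoxybenzyl)oxy]-3-methyl-5,8-dioxo-5,8-dihydronaphthalene-1-carboxylate, via acid chloride 33 (not isolated)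
Conditions: 32, 1-chloro-N,N,2-trimethylprop-1-en-1-amine, CH2Cl2, 0 °C; then 28, NaH, THF, 0 °C
Reagents that add atoms: none
Why: The Ghosez reagent makes the acid chloride without releasing HCl, and the sodium salt of the weakly nucleophilic vinylogous amide 28 is then N-acylated (amide formation from an acid chloride).

Step 19
Reactants: 34 4-methoxybenzyl 6-[(Z)-3-iodo-2-methylprop-2-enamido]-2,4-bis[(4-methoxybenzyl)oxy]-3-methyl-5,8-dioxo-5,8-dihydronaphthalene-1-carboxylate; 16 (E)-alkenylboronate of the C4–C17 chain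
Product: 35 tris(4-methoxybenzyl)-protected rifsaliniketal (4-methoxybenzyl ester, 6-O- and 8-O-(4-methoxybenzyl) ethers)
Conditions: Pd(dppf)Cl2 (10 mol %), K3PO4, THF/H2O, rt
Reagents that add atoms: none
Why: Suzuki–Miyaura coupling of the alkenyl iodide with the alkenylboronate proceeds with retention at both carbons and should give the (2Z,4E)-diene, the free hydroxyls, ketal and esters being tolerated.

Step 20
Reactants: 35 tris(4-methoxybenzyl)-protected rifsaliniketal
Product: 36 rifsaliniketal
Conditions: TFA/CH2Cl2 (1:9), anisole, 0 °C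
Reagents that add atoms: none
Why: Acidolysis of the 4-methoxybenzyl ester and the two aryl 4-methoxybenzyl ethers, with anisole to trap the benzyl cations, should free the acid and both phenols, while the bicyclic ketal is the thermodynamic form under acid and should persist.

**Compound list**

1 | 2-methylpropane-1,3-diol | CC(CO)CO | starting material
2 | but-3-en-2-yl acetate (racemic) | CC(OC(C)=O)C=C | starting material
3 | (3S,4S)-2,4-dimethylhex-5-ene-1,3-diol (both C2 epimers) | C=C[C@H](C)[C@H](O)C(C)CO | intermediate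
4 | (3S,4S,6S,7S)-3,5,7-trimethylnona-1,8-diene-4,6-diol | C=C[C@H](C)[C@H](O)C(C)[C@@H](O)[C@@H](C)C=C | intermediate
5 | (2S,3R,4R,5R,6S)-6-[(2S)-but-3-en-2-yl]-2-(iodomethyl)-3,5-dimethyloxan-4-ol | IC[C@@H]1[C@H](C)[C@H](O)[C@@H](C)[C@@H](O1)[C@@H](C)C=C | intermediate
6 | 2-[4-hydroxy-6-(iodomethyl)-3,5-dimethyloxan-2-yl]propanal (C11 aldehyde) | IC[C@@H]1[C@H](C)[C@H](O)[C@@H](C)[C@@H](O1)[C@@H](C)C=O | intermediate
7 | 2-[4-hydroxy-6-(iodomethyl)-3,5-dimethyloxan-2-yl]propan-1-ol | IC[C@@H]1[C@H](C)[C@H](O)[C@@H](C)[C@@H](O1)[C@@H](C)CO | intermediate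
8 | 2-[4-hydroxy-6-(iodomethyl)-3,5-dimethyloxan-2-yl]-4-methylhex-5-en-3-ol | IC[C@@H]1[C@H](C)[C@H](O)[C@@H](C)[C@@H](O1)[C@@H](C)[C@H](O)[C@H](C)C=C | intermediate
9 | 3-hydroxy-4-[4-hydroxy-6-(iodomethyl)-3,5-dimethyloxan-2-yl]-2-methylpentanal | IC[C@@H]1[C@H](C)[C@H](O)[C@@H](C)[C@@H](O1)[C@@H](C)[C@H](O)[C@H](C)C=O | intermediate
10 | but-3-en-2-one | C=CC(C)=O | starting material
11 | 7-hydroxy-8-[4-hydroxy-6-(iodomethyl)-3,5-dimethyloxan-2-yl]-6-methylnonane-2,5-dione | IC[C@@H]1[C@H](C)[C@H](O)[C@@H](C)[C@@H](O1)[C@@H](C)[C@H](O)[C@H](C)C(=O)CCC(C)=O | intermediate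
12 | 5,7-dihydroxy-8-[4-hydroxy-6-(iodomethyl)-3,5-dimethyloxan-2-yl]-6-methylnonan-2-one (C11/C13 anti) | IC[C@@H]1[C@H](C)[C@H](O)[C@@H](C)[C@@H](O1)[C@@H](C)[C@H](O)[C@H](C)[C@@H](O)CCC(C)=O | intermediate
13 | 2-(iodomethyl)-3,5-dimethyl-6-{1-[(1S,3R,4R,5S)-1,4-dimethyl-2,8-dioxabicyclo[3.2.1]octan-3-yl]ethyl}oxan-4-ol | IC[C@@H]1[C@H](C)[C@H](O)[C@@H](C)[C@@H](O1)[C@@H](C)[C@@H]2O[C@@]3(C)CC[C@H](O3)[C@H]2C | intermediate
14 | (3S,4S,5R,6R,7R)-7-[(1S,3S,4R,5S)-1,4-dimethyl-2,8-dioxabicyclo[3.2.1]octan-3-yl]-3,5-dimethyloct-1-ene-4,6-diol | C=C[C@H](C)[C@H](O)[C@@H](C)[C@@H](O)[C@@H](C)[C@@H]1O[C@@]2(C)CC[C@H](O2)[C@H]1C | intermediate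
15 | 4,4,5,5-tetramethyl-2-vinyl-1,3,2-dioxaborolane | C=CB1OC(C)(C)C(C)(C)O1 | starting material
16 | (E)-alkenylboronate of the C4–C17 chain (pinacol ester) | CC1(C)OB(OC1(C)C)/C=C/[C@H](C)[C@H](O)[C@@H](C)[C@@H](O)[C@@H](C)[C@@H]1O[C@@]2(C)CC[C@H](O2)[C@H]1C | intermediate
17 | 2,4-dihydroxy-3-methylbenzoic acid | Cc1c(O)ccc(C(=O)O)c1O | starting material
18 | 2,4-dihydroxy-5-iodo-3-methylbenzoic acid | Cc1c(O)c(I)cc(C(=O)O)c1O | intermediate
19 | 4-methoxybenzyl 5-iodo-2,4-bis[(4-methoxybenzyl)oxy]-3-methylbenzoate | COc1ccc(COC(=O)c2cc(I)c(OCc3ccc(OC)cc3)c(C)c2OCc2ccc(OC)cc2)cc1 | intermediate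
20 | 3,4-diisopropoxycyclobut-3-ene-1,2-dione | CC(C)OC1=C(OC(C)C)C(=O)C1=O | starting material
21 | 4-hydroxy-2,3-diisopropoxycyclobut-2-en-1-one (racemic) | CC(C)OC1=C(OC(C)C)C(O)C1=O | intermediate
22 | 3-isopropoxycyclobut-3-ene-1,2-dione | CC(C)OC1=CC(=O)C1=O | intermediate
23 | arylmagnesium chloride from 19 | COc1ccc(COC(=O)c2cc([Mg]Cl)c(OCc3ccc(OC)cc3)c(C)c2OCc2ccc(OC)cc2)cc1 | intermediate
24 | 4-methoxybenzyl 5-(1-hydroxy-2-isopropoxy-4-oxocyclobut-2-en-1-yl)-2,4-bis[(4-methoxybenzyl)oxy]-3-methylbenzoate (racemic) | CC(C)OC1=CC(=O)C1(O)c1cc(C(=O)OCc2ccc(OC)cc2)c(OCc2ccc(OC)cc2)c(C)c1OCc1ccc(OC)cc1 | intermediate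
25 | aryl vinylketene (aryl cis to the ketene-bearing carbon) | O=C=C/C(OC(C)C)=C(/O)c1cc(C(=O)OCc2ccc(OC)cc2)c(OCc2ccc(OC)cc2)c(C)c1OCc1ccc(OC)cc1 | intermediate
26 | 4-methoxybenzyl 5,8-dihydroxy-6-isopropoxy-2,4-bis[(4-methoxybenzyl)oxy]-3-methylnaphthalene-1-carboxylate | CC(C)Oc1cc(O)c2c(C(=O)OCc3ccc(OC)cc3)c(OCc3ccc(OC)cc3)c(C)c(OCc3ccc(OC)cc3)c2c1O | intermediate
27 | 4-methoxybenzyl 6-isopropoxy-2,4-bis[(4-methoxybenzyl)oxy]-3-methyl-5,8-dioxo-5,8-dihydronaphthalene-1-carboxylate | CC(C)OC1=CC(=O)c2c(C(=O)OCc3ccc(OC)cc3)c(OCc3ccc(OC)cc3)c(C)c(OCc3ccc(OC)cc3)c2C1=O | intermediate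
28 | 4-methoxybenzyl 6-amino-2,4-bis[(4-methoxybenzyl)oxy]-3-methyl-5,8-dioxo-5,8-dihydronaphthalene-1-carboxylate | NC1=CC(=O)c2c(C(=O)OCc3ccc(OC)cc3)c(OCc3ccc(OC)cc3)c(C)c(OCc3ccc(OC)cc3)c2C1=O | intermediate
29 | prop-2-yn-1-ol | C#CCO | starting material
30 | (Z)-alkenylmagnesium bromide alkoxide | C/C(=C/[Mg]Br)CO[Mg]Br | intermediate
31 | (Z)-3-iodo-2-methylprop-2-en-1-ol | C/C(=C/I)CO | intermediate
32 | (Z)-3-iodo-2-methylprop-2-enoic acid | C/C(=C/I)C(=O)O | intermediate
33 | (Z)-3-iodo-2-methylprop-2-enoyl chloride | C/C(=C/I)C(Cl)=O | intermediate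
34 | 4-methoxybenzyl 6-[(Z)-3-iodo-2-methylprop-2-enamido]-2,4-bis[(4-methoxybenzyl)oxy]-3-methyl-5,8-dioxo-5,8-dihydronaphthalene-1-carboxylate | C/C(=C/I)C(=O)NC1=CC(=O)c2c(C(=O)OCc3ccc(OC)cc3)c(OCc3ccc(OC)cc3)c(C)c(OCc3ccc(OC)cc3)c2C1=O | intermediate
35 | tris(4-methoxybenzyl)-protected rifsaliniketal | C/C(=C/C=C/[C@H](C)[C@H](O)[C@@H](C)[C@@H](O)[C@@H](C)[C@@H]1O[C@@]2(C)CC[C@H](O2)[C@H]1C)C(=O)NC1=CC(=O)c2c(C(=O)OCc3ccc(OC)cc3)c(OCc3ccc(OC)cc3)c(C)c(OCc3ccc(OC)cc3)c2C1=O | intermediate
36 | rifsaliniketal | C/C(=C/C=C/[C@H](C)[C@H](O)[C@@H](C)[C@@H](O)[C@@H](C)[C@@H]1O[C@@]2(C)CC[C@H](O2)[C@H]1C)C(=O)NC1=CC(=O)c2c(C(=O)O)c(O)c(C)c(O)c2C1=O | target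

**Count and risks**

Total step count: 20. Longest linear sequence: 11 steps (steps 1–9, 19, 20).

Steps most likely to fail:

Step 6 (Stetter reaction). Under the basic, warm conditions the unprotected β-hydroxy aldehyde 9 may dehydrate or undergo retro-aldol cleavage, and the primary iodide may alkylate the amine or the carbene, before the acyl anion equivalent adds to 10. The fallback sets out from homoallylic alcohol 8 and returns at ketal 13, and builds the ketone by carbonyl addition and oxidation instead of umpolung. Both hydroxyls of 8 are silylated (TESOTf, 2,6-lutidine) to bis(triethylsilyl) ether F1, and ozonolysis (O3, then PPh3) gives aldehyde F2. Addition of [2-(2-methyl-1,3-dioxolan-2-yl)ethyl]magnesium bromide gives carbinol F3 as a mixture at C13, and Dess–Martin oxidation gives ketone F4. HF·pyridine removes both silyl groups to give hydroxy ketone F5, Me4NBH(OAc)3 gives anti diol F6, and CSA in wet CH2Cl2 exchanges the dioxolane for the bicyclic ketal 13.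

Step 14 (ring expansion). The six-electron closure onto the crowded carbon C4a may be slow, and the C4 hydroxyl of hydroquinone 26 may transesterify the peri ester before it is oxidised. The fallback sets out from carbinol 24 and returns at quinone 27, and makes this lactonisation the intended path. Thermolysis under argon followed by CSA should give peri-lactone F7. Oxidation with PhI(OAc)2 in aqueous MeCN (oxidation of a para-oxygenated phenol to the quinone) opens it to quinone acid F8, and 4-methoxybenzyl chloride with K2CO3 re-forms ester 27.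

Step 19 (Suzuki coupling). The N-acylaminoquinone may be attacked by hydroxide or reduced under the basic palladium conditions before transmetalation. The fallback sets out from boronate 16, acid 32 and aminoquinone 28 and returns at the target 36, and forms the diene before the quinone is attached. Suzuki coupling of 16 with 32 gives dienoic acid F9, and silylation (TESOTf, 2,6-lutidine, aqueous work-up to cleave the silyl ester) gives bis(triethylsilyl) ether F10. The Ghosez reagent gives acid chloride F11, and acylation of the sodium salt of 28 gives protected amide F12. The acid treatment of step 20, with water added, then removes the silyl and 4-methoxybenzyl groups together.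

**Further compounds**

F1 | step 6 | bis(triethylsilyl) ether of 8 | IC[C@@H]1[C@H](C)[C@H](O[Si](CC)(CC)CC)[C@@H](C)[C@@H](O1)[C@@H](C)[C@H](O[Si](CC)(CC)CC)[C@H](C)C=C
F2 | step 6 | C13 aldehyde from F1 | IC[C@@H]1[C@H](C)[C@H](O[Si](CC)(CC)CC)[C@@H](C)[C@@H](O1)[C@@H](C)[C@H](O[Si](CC)(CC)CC)[C@H](C)C=O
F3 | step 6 | C13 carbinol with dioxolane tail (C13 epimers) | IC[C@@H]1[C@H](C)[C@H](O[Si](CC)(CC)CC)[C@@H](C)[C@@H](O1)[C@@H](C)[C@H](O[Si](CC)(CC)CC)[C@H](C)C(O)CCC1(C)OCCO1
F4 | step 6 | C13 ketone with dioxolane tail | IC[C@@H]1[C@H](C)[C@H](O[Si](CC)(CC)CC)[C@@H](C)[C@@H](O1)[C@@H](C)[C@H](O[Si](CC)(CC)CC)[C@H](C)C(=O)CCC1(C)OCCO1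
F5 | step 6 | desilylated hydroxy ketone with dioxolane tail | IC[C@@H]1[C@H](C)[C@H](O)[C@@H](C)[C@@H](O1)[C@@H](C)[C@H](O)[C@H](C)C(=O)CCC1(C)OCCO1
F6 | step 6 | C11/C13 anti diol with dioxolane tail | IC[C@@H]1[C@H](C)[C@H](O)[C@@H](C)[C@@H](O1)[C@@H](C)[C@H](O)[C@H](C)[C@@H](O)CCC1(C)OCCO1
F7 | step 14 | peri-lactone (naphtho[1,8-bc]furan-2-one with free C1 hydroxyl) | O=C1Oc2cc(OC(C)C)c(O)c3c(OCc4ccc(OC)cc4)c(C)c(OCc4ccc(OC)cc4)c1c23
F8 | step 14 | 6-isopropoxy-2,4-bis[(4-methoxybenzyl)oxy]-3-methyl-5,8-dioxo-5,8-dihydronaphthalene-1-carboxylic acid | CC(C)OC1=CC(=O)c2c(C(=O)O)c(OCc3ccc(OC)cc3)c(C)c(OCc3ccc(OC)cc3)c2C1=O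
F9 | step 19 | (2Z,4E)-dienoic acid of the C1–C17 chain | C/C(=C/C=C/[C@H](C)[C@H](O)[C@@H](C)[C@@H](O)[C@@H](C)[C@@H]1O[C@@]2(C)CC[C@H](O2)[C@H]1C)C(=O)O
F10 | step 19 | 7,9-bis(triethylsilyl) ether of F9 | C/C(=C/C=C/[C@H](C)[C@H](O[Si](CC)(CC)CC)[C@@H](C)[C@@H](O[Si](CC)(CC)CC)[C@@H](C)[C@@H]1O[C@@]2(C)CC[C@H](O2)[C@H]1C)C(=O)O
F11 | step 19 | acid chloride of F10 | C/C(=C/C=C/[C@H](C)[C@H](O[Si](CC)(CC)CC)[C@@H](C)[C@@H](O[Si](CC)(CC)CC)[C@@H](C)[C@@H]1O[C@@]2(C)CC[C@H](O2)[C@H]1C)C(Cl)=O
F12 | step 19 | 7,9-bis(triethylsilyl) ether of 35 | C/C(=C/C=C/[C@H](C)[C@H](O[Si](CC)(CC)CC)[C@@H](C)[C@@H](O[Si](CC)(CC)CC)[C@@H](C)[C@@H]1O[C@@]2(C)CC[C@H](O2)[C@H]1C)C(=O)NC1=CC(=O)c2c(C(=O)OCc3ccc(OC)cc3)c(OCc3ccc(OC)cc3)c(C)c(OCc3ccc(OC)cc3)c2C1=O
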